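**Retrosynthetic overview**
1. The target, an ent-labdane, is reached from diol ester 18 by reduction of the C-15 enoate and Yamaguchi angeloylation of O-3; no ring work follows ring A.
2. Ring A is closed last, at C3–C4: Ti(III) opens a C4/C18 epoxide on the C-5 arm to a tertiary C-4 radical, which adds 6-exo to the C-3 aldehyde on the C-10 arm. The enabling feature is the ring-A array O–C3H–C4(CH3)(C18H2–O), a 1,3-diol whose quaternary carbon sits next to the carbinol, held between the trans C-5/C-10 positions of ring B.
3. Ring B and ten carbons come from (1S)-(−)-verbenone: C2(=O)→C8, C3→C9, C4→C10, 4-CH3→C20, C5→C5, C7→C6, C1→C7, CMe2 bridge→C4/C18/C19. Cyclobutane cleavage turns the bridge into the isopropenyl group on C-5.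
4. C-10 is set by cuprate addition anti to the bridge, the C-9 chain by Mukaiyama–Michael/HWE on the regio-defined enolate, C-17 by Wittig methylenation.
5. Ring order: ring B is released from the pinane (step 4), then ring A is closed (step 9).

Key step: step 9

Remark: labdane numbering is used for all intermediates (C-18 = the hydroxymethyl carbon on C-4); the epoxide in 11–15 is carried as a mixture of C-4 epimers because C-4 is re-set in step 9.

**Step 1**
Reactants: 1 (1S,5S)-(−)-verbenone; 2 (3-bromopropoxy)(tert-butyl)diphenylsilane
Product: 4 TMS enol ether of the 1,4-adduct, via Grignard reagent 3 (not isolated)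
Conditions: 2, Mg, THF, 40 °C; then CuBr·SMe2 (10 mol %), TMSCl, HMPA, 1, THF, −78 → −30 °C; Et3N/pentane work-up
Reagents that add atoms: chlorotrimethylsilane, C[Si](C)(C)Cl
Why: TMSCl-accelerated copper-catalysed conjugate addition of a Grignard reagent to the β,β-disubstituted enone should take place anti to the gem-dimethyl bridge of the pinane, which sets the C-10 quaternary centre (new chain trans to the future C-5 substituent), and the enolate is caught regiospecifically as the C8–C9 silyl enol ether.

**Step 2**
Reactants: 4 TMS enol ether; 5 but-3-en-2-one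
Product: 6 diketone
Conditions: Sc(OTf)3 (10 mol %), CH2Cl2, −78 → −40 °C; then 1 M HCl, THF, 0 °C
Reagents that add atoms: none
Why: Mukaiyama–Michael addition can only occur at C-9 of the regio-defined silyl enol ether and should again proceed anti to the gem-dimethyl bridge, giving one C-9 epimer whose configuration is corrected in step 4.

**Step 3**
Reactants: 6 diketone; 7 triethyl phosphonoacetate
Product: 8 (E)-enoate
Conditions: NaH, THF, 0 °C → rt; chromatographic removal of the Z isomer
Reagents that add atoms: none
Why: Horner–Wadsworth–Emmons olefination should take the unhindered methyl ketone in preference to the C-8 ketone, which is flanked by the bridgehead and the substituted C-9, and should give the E enoate as the major isomer.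

**Step 4**
Reactants: 8 (E)-enoate
Product: 10 isopropenyl ketone, via tertiary chloride 9 (not isolated)
Conditions: HCl (g), AcOH, rt; evaporate; DBU, toluene, 80 °C
Reagents that add atoms: none
Why: acid-promoted cyclobutane cleavage of the pinan-2-one (C7–C4 heterolysis to a tertiary cation and the C-8 enol, chloride capture) followed by E2 elimination toward the methyl groups should give the isopropenyl group with C-5 untouched, while DBU equilibrates C-9 next to the ketone to the isomer with all three carbon chains equatorial.

**Step 5**
Reactants: 10 isopropenyl ketone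
Product: 11 epoxy ketone
Conditions: mCPBA, NaHCO3, CH2Cl2, 0 °C
Reagents that add atoms: meta-chloroperoxybenzoic acid, OOC(=O)c1cccc(Cl)c1
Why: Prilezhaev epoxidation should be selective because the isopropenyl group is the only electron-rich alkene (the enoate is deactivated and buffered peracid at 0 °C should not oxidise the hindered ketone), and the C-4 epimer mixture is of no consequence.

**Step 6**
Reactants: 11 epoxy ketone; 12 methyltriphenylphosphonium bromide
Product: 13 8(17)-methylene epoxide
Conditions: KOtBu, toluene, 0 °C → rt
Reagents that add atoms: none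
Why: Wittig methylenation of the C-8 ketone installs C-17 under conditions in which a 2,2-disubstituted epoxide, the silyl ether and the β,β-disubstituted enoate should be inert, and C-9 is already the thermodynamic epimer.

**Step 7**
Reactants: 13 8(17)-methylene epoxide
Product: 14 primary alcohol
Conditions: TBAF, THF, 0 °C → rt
Reagents that add atoms: none
Why: fluoride-mediated desilylation frees the C-3 hydroxyl without touching the epoxide, the enoate or the alkenes.

**Step 8**
Reactants: 14 primary alcohol
Product: 15 epoxy aldehyde
Conditions: Dess–Martin periodinane, NaHCO3, CH2Cl2, 0 °C → rt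
Reagents that add atoms: none
Why: buffered Dess–Martin oxidation gives the C-3 aldehyde under neutral conditions that the epoxide tolerates, and no epimerisable centre lies next to the new carbonyl.

**Step 9**
Reactants: 15 epoxy aldehyde
Product: 18 diol ester (ring A closed), via β-titanoxy C-4 radical 16 (not isolated), via bis-titanium(IV) alkoxide 17 (not isolated)
Conditions: Cp2TiCl2 (2.5 equiv), Zn dust, THF, rt; 15 added slowly to the green Cp2TiCl solution; then 1 M HCl, 0 °C
Reagents that add atoms: none
Why: Cp2TiCl (the Nugent–RajanBabu reagent) transfers one electron to the epoxide and opens it at the more substituted C4–O bond, so both epoxide epimers converge on one planar tertiary C-4 radical carrying C-18 as CH2O–Ti; this radical adds to the C-3 aldehyde carbon and the resulting oxygen radical is captured by a second Ti(III), which makes the otherwise reversible carbonyl addition productive and gives the complete 3-hydroxy-4-methyl-4-hydroxymethyl array after protonation. The closest known reaction type is the titanocene(III)-mediated reductive epoxide opening with intramolecular addition of the β-titanoxy radical to aldehydes and ketones (Barbier-type epoxide–carbonyl cyclisation to cycloalkanols). Ring A closes by 6-exo-trig radical attack on the C=O carbon through a chair transition state trans-fused to the ring-B chair, because the radical arm on C-5 and the aldehyde arm on C-10 are trans and both equatorial. At C-4 the bulky CH2OTiCp2Cl group should sit pseudo-equatorial and the methyl group pseudo-axial (syn to 10-CH3), giving the equatorial hydroxymethyl group; at C-3 the titanium-bound aldehyde oxygen should take the pseudo-equatorial position, giving the equatorial 3-hydroxyl. The step needs chemoselective activation of the epoxide (Ti(III) does not reduce the aliphatic aldehyde, the enoate or the alkenes), closure faster than trapping of the radical by Ti(III) (slow for a tertiary radical), and no attack on the 8(17)- or 13-alkene (either would need a boat ring B or a large ring).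

**Step 10**
Reactants: 18 diol ester
Product: 19 triol
Conditions: DIBAL-H (5 equiv), CH2Cl2, −78 → −20 °C; Rochelle salt
Reagents that add atoms: none
Why: DIBAL-H 1,2-reduction of the α,β-unsaturated ester gives the E allylic alcohol without touching the isolated alkenes.

**Step 11**
Reactants: 19 triol
Product: 20 15,18-bis-TBS ether
Conditions: TBSCl (2.2 equiv), imidazole, CH2Cl2, 0 °C
Reagents that add atoms: tert-butyldimethylsilyl chloride, CC(C)(C)[Si](C)(C)Cl
Why: silylation should take the two primary hydroxyls (allylic C-15 and neopentyl C-18) well before the secondary C-3 hydroxyl next to the quaternary carbon.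

**Step 12**
Reactants: 20 15,18-bis-TBS ether; 21 angelic acid
Product: 23 3-angelate bis-TBS ether, via angelic 2,4,6-trichlorobenzoic anhydride 22 (not isolated)
Conditions: 21, 2,4,6-trichlorobenzoyl chloride, Et3N, toluene, rt; then 20, 80 °C
Reagents that add atoms: none
Why: Yamaguchi esterification through the mixed anhydride, run without a nucleophilic amine catalyst, should acylate the hindered equatorial 3-hydroxyl while keeping the Z geometry of the angeloyl group.

**Step 13**
Reactants: 23 3-angelate bis-TBS ether
Product: 24 CNP0118197.1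
Conditions: HF·pyridine, pyridine, THF, 0 °C → rt
Reagents that add atoms: none
Why: acidic fluoride desilylation frees both primary hydroxyls while leaving the angelate in place and avoiding base-induced 1,3-acyl migration from O-3 to O-18.

**Compound list**
1 | (1S,5S)-(−)-verbenone (4,6,6-trimethylbicyclo[3.1.1]hept-3-en-2-one) | CC1=CC(=O)[C@H]2C[C@@H]1C2(C)C | starting material
2 | (3-bromopropoxy)(tert-butyl)diphenylsilane | BrCCCO[Si](c1ccccc1)(c1ccccc1)C(C)(C)C | starting material
3 | [3-(tert-butyldiphenylsilyloxy)propyl]magnesium bromide | Br[Mg]CCCO[Si](c1ccccc1)(c1ccccc1)C(C)(C)C | intermediate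
4 | TMS enol ether: 4,6,6-trimethyl-4-[3-(tert-butyldiphenylsilyloxy)propyl]-2-(trimethylsilyloxy)bicyclo[3.1.1]hept-2-ene, silyloxypropyl chain anti to the CMe2 bridge | C[C@]1(CCCO[Si](c3ccccc3)(c3ccccc3)C(C)(C)C)C=C(O[Si](C)(C)C)[C@H]2C[C@@H]1C2(C)C | intermediate
5 | but-3-en-2-one (methyl vinyl ketone) | C=CC(C)=O | starting material
6 | diketone: 4,6,6-trimethyl-3-(3-oxobutyl)-4-[3-(tert-butyldiphenylsilyloxy)propyl]bicyclo[3.1.1]heptan-2-one, both chains anti to the CMe2 bridge | C[C@]1(CCCO[Si](c3ccccc3)(c3ccccc3)C(C)(C)C)[C@@H](CCC(C)=O)C(=O)[C@H]2C[C@@H]1C2(C)C | intermediate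
7 | triethyl phosphonoacetate | CCOC(=O)CP(=O)(OCC)OCC | starting material
8 | (E)-enoate: as 6, with the 3-oxobutyl group converted into (3E)-5-ethoxy-3-methyl-5-oxopent-3-enyl | C[C@]1(CCCO[Si](c3ccccc3)(c3ccccc3)C(C)(C)C)[C@@H](CC/C(C)=C/C(=O)OCC)C(=O)[C@H]2C[C@@H]1C2(C)C | intermediate
9 | tertiary chloride: ring-B cyclohexanone (C-8 ketone) with 5-(2-chloropropan-2-yl), 10-methyl, 10-(3-silyloxypropyl) and the C-9 enoate chain, C-9 still in the kinetic configuration (chain cis to the silyloxypropyl group) | O=C1CC[C@H](C(C)(C)Cl)[C@@](C)(CCCO[Si](c2ccccc2)(c2ccccc2)C(C)(C)C)[C@H]1CC/C(C)=C/C(=O)OCC | intermediate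
10 | isopropenyl ketone: ring-B cyclohexanone (C-8 ketone) with 5-isopropenyl, 10-methyl, 10-[3-(tert-butyldiphenylsilyloxy)propyl] and 9-[(3E)-5-ethoxy-3-methyl-5-oxopent-3-enyl]; isopropenyl, 10-methyl and C-9 chain on one face, silyloxypropyl chain on the other | O=C1CC[C@H](C(C)=C)[C@@](C)(CCCO[Si](c2ccccc2)(c2ccccc2)C(C)(C)C)[C@@H]1CC/C(C)=C/C(=O)OCC | intermediate
11 | epoxy ketone: as 10, with the isopropenyl group converted into 2-methyloxiran-2-yl (both C-4 epimers) | O=C1CC[C@H](C2(C)CO2)[C@@](C)(CCCO[Si](c3ccccc3)(c3ccccc3)C(C)(C)C)[C@@H]1CC/C(C)=C/C(=O)OCC | intermediate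
12 | methyltriphenylphosphonium bromide | C[P+](c1ccccc1)(c1ccccc1)c1ccccc1.[Br-] | starting material
13 | 8(17)-methylene epoxide: as 11, with the C-8 ketone converted into C=CH2 | C=C1CC[C@H](C2(C)CO2)[C@@](C)(CCCO[Si](c3ccccc3)(c3ccccc3)C(C)(C)C)[C@@H]1CC/C(C)=C/C(=O)OCC | intermediate
14 | primary alcohol: as 13, with the silyl ether converted into 3-hydroxypropyl | C=C1CC[C@H](C2(C)CO2)[C@@](C)(CCCO)[C@@H]1CC/C(C)=C/C(=O)OCC | intermediate
15 | epoxy aldehyde: as 14, with the 10-substituent converted into 3-oxopropyl (C-3 aldehyde) | C=C1CC[C@H](C2(C)CO2)[C@@](C)(CCC=O)[C@@H]1CC/C(C)=C/C(=O)OCC | intermediate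
16 | β-titanoxy tertiary C-4 radical from epoxide opening (Cp drawn σ-bonded) | C=C1CC[C@H]([C](C)CO[Ti](Cl)(C2C=CC=C2)C2C=CC=C2)[C@@](C)(CCC=O)[C@@H]1CC/C(C)=C/C(=O)OCC | intermediate
17 | 3,18-bis[chlorobis(cyclopentadienyl)titanium(IV)] alkoxide of 18 | C=C1CC[C@H]2[C@@](C)(CC[C@@H](O[Ti](Cl)(C3C=CC=C3)C3C=CC=C3)[C@]2(C)CO[Ti](Cl)(C3C=CC=C3)C3C=CC=C3)[C@@H]1CC/C(C)=C/C(=O)OCC | intermediate
18 | diol ester: ethyl 3,18-dihydroxy-ent-labda-8(17),13E-dien-15-oate; trans-decalin, 3-OH equatorial, 4-CH2OH equatorial (trans to 10-CH3), 4-CH3 axial | C=C1CC[C@H]2[C@@](C)(CC[C@@H](O)[C@]2(C)CO)[C@@H]1CC/C(C)=C/C(=O)OCC | intermediate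
19 | triol: ent-labda-8(17),13E-diene-3,15,18-triol with the configuration of 18 | C=C1CC[C@H]2[C@@](C)(CC[C@@H](O)[C@]2(C)CO)[C@@H]1CC/C(C)=C/CO | intermediate
20 | 15,18-bis(tert-butyldimethylsilyl) ether of 19, 3-OH free | C=C1CC[C@H]2[C@@](C)(CC[C@@H](O)[C@]2(C)CO[Si](C)(C)C(C)(C)C)[C@@H]1CC/C(C)=C/CO[Si](C)(C)C(C)(C)C | intermediate
21 | angelic acid, (Z)-2-methylbut-2-enoic acid | C/C=C(/C)C(=O)O | starting material
22 | angelic 2,4,6-trichlorobenzoic anhydride | C/C=C(/C)C(=O)OC(=O)c1c(Cl)cc(Cl)cc1Cl | intermediate
23 | 3-O-angeloyl 15,18-bis-TBS ether | C=C1CC[C@H]2[C@@](C)(CC[C@@H](OC(=O)/C(C)=C\C)[C@]2(C)CO[Si](C)(C)C(C)(C)C)[C@@H]1CC/C(C)=C/CO[Si](C)(C)C(C)(C)C | intermediate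
24 | CNP0118197.1: 3-O-angeloyl ent-labda-8(17),13E-diene-3,15,18-triol (3-angelate equatorial, 4-CH2OH equatorial, 4-CH3 axial, 10-CH3 axial, H-5 and H-9 trans to 10-CH3) | C=C1CC[C@H]2[C@@](C)(CC[C@@H](OC(=O)/C(C)=C\C)[C@]2(C)CO)[C@@H]1CC/C(C)=C/CO | target

**Totals**
Total step count: 13. Longest linear sequence: 13 steps, from verbenone 1.

**Steps most likely to fail**

Step 9. The tertiary radical may be intercepted by Ti(III) before it closes onto the aldehyde (mixed disproportionation to an allylic alcohol, or simple reduction), or the closure may proceed with poor facial discrimination at the aldehyde or at the radical centre. The fallback replaces the radical closure by a polar, chelate-controlled one; it sets out from alcohol 14 and returns at diol ester 18. Titanium(III)-catalysed isomerisation of the epoxide (catalytic Cp2TiCl2, Mn, collidine hydrochloride) would give the allylic diol F1. Double Dess–Martin oxidation would give the enal aldehyde F2. Intramolecular reductive aldol cyclisation with Stryker's reagent should then deliver hydride to the 2-substituted acrolein and add the resulting copper enolate to the C-3 aldehyde through a chelated chair with both oxygen-bearing groups equatorial, giving the β-hydroxy aldehyde F3. Reduction of the neopentyl aldehyde with NaBH4 in MeOH at 0 °C leads to 18.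

Step 4. Proton loss from the tertiary cation or chloride may be unselective, going toward C-5 to give the tetrasubstituted isopropylidene isomer and erase the C-5 stereocentre; the cation may also be captured by internal nucleophiles, or the silyl ether may be cleaved by the acid. The fallback separates ring opening from alkene formation and uses a syn-elimination; it sets out from enoate 8 and returns at isopropenyl ketone 10. Hydrative ring opening (2 M H2SO4, THF–H2O, 40 °C, which also equilibrates C-9) would give the tertiary carbinol F4. Dehydration with Burgess reagent (benzene, 50 °C) proceeds by an intramolecular syn-elimination that should remove a methyl hydrogen and so give 10.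

Step 12. Acyl transfer to the hindered hydroxyl next to the quaternary carbon may be slow enough for the activated angeloyl unit to isomerise from Z to E (tiglate formation), and forcing conditions may provoke silyl migration. The fallback builds the Z alkene on the ester after acylation; it sets out from bis-silyl ether 20 and returns at angelate 23. Esterification of 20 with 2-[bis(2,2,2-trifluoroethoxy)phosphoryl]propanoic acid (DCC, DMAP, CH2Cl2) would give the phosphonopropionate F5. Still–Gennari olefination with acetaldehyde (KHMDS, 18-crown-6, THF, −78 °C) should give the (Z)-2-methylbut-2-enoate, which is 23.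

**Further compounds**
F1 | step 9 | allylic diol: as 14, with the epoxide converted into 3-hydroxyprop-1-en-2-yl on C-5 | C=C1CC[C@H](C(=C)CO)[C@@](C)(CCCO)[C@@H]1CC/C(C)=C/C(=O)OCC
F2 | step 9 | enal aldehyde: 5-(3-oxoprop-1-en-2-yl) and 10-(3-oxopropyl) on ring B | C=C1CC[C@H](C(=C)C=O)[C@@](C)(CCC=O)[C@@H]1CC/C(C)=C/C(=O)OCC
F3 | step 9 | β-hydroxy aldehyde: as 18, with C-18 as CHO | C=C1CC[C@H]2[C@@](C)(CC[C@@H](O)[C@]2(C)C=O)[C@@H]1CC/C(C)=C/C(=O)OCC
F4 | step 4 | tertiary carbinol: as 10, with 5-(2-hydroxypropan-2-yl) in place of isopropenyl | O=C1CC[C@H](C(C)(C)O)[C@@](C)(CCCO[Si](c2ccccc2)(c2ccccc2)C(C)(C)C)[C@@H]1CC/C(C)=C/C(=O)OCC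
F5 | step 12 | 3-O-{2-[bis(2,2,2-trifluoroethoxy)phosphoryl]propanoyl} ester of 20 | C=C1CC[C@H]2[C@@](C)(CC[C@@H](OC(=O)C(C)P(=O)(OCC(F)(F)F)OCC(F)(F)F)[C@]2(C)CO[Si](C)(C)C(C)(C)C)[C@@H]1CC/C(C)=C/CO[Si](C)(C)C(C)(C)C
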